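Remark on the chemistry: the target has no stereocentre and its prenyl double bonds carry no E/Z descriptor. The only geometry the route must set is the E alkene of 7 and 9, which disappears on aromatisation. TIPS = tri(propan-2-yl)silyl.

## The problem

The target is a bibenzyl whose benzoic acid ring (ring A) is hexasubstituted: C1 CO2H, C2 OMe, C3 prenyl, C4 OH, C5 prenyl, C6 CH2CH2–ring B (a 4-hydroxyphenyl group). Every position of ring A is occupied, so a substituent added to a preformed ring must enter between two neighbours, and a stepwise substitution route faces a regiochemical question at six carbons. The two oxygens are differentiated against the natural bias of a resorcylate: the chelated, hindered oxygen at C2 is methylated and the exposed one at C4 is free. Both prenyl groups sit ortho to the free C4 hydroxyl. Acid closes them to chromans, hydrogenation is excluded (so the bridge cannot come from a stilbene once they are present), and electrophilic halogen attacks them. The acid is flanked at both ortho positions and is para to a hydroxyl, so ester hydrolysis at its carbonyl carbon is blocked and strong acid risks protodecarboxylation. Ring B must stay masked while ring A is made.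

The feature that opens the problem: ring A is a resorcinol monomethyl ether with a carbon substituent on the carbon between the two oxygens. The edge C2(OMe)–C3(prenyl) is the imprint of an alkoxyalkyne. C4(–OH), C5(prenyl), C6(CH2CH2Ar) and C1 are the oxygen and the four carbons of a vinylketene O=C=CH–C(R)=CH–R′. The one ring carbon such an annulation leaves as C–H is C1, which is para to the new hydroxyl and ortho to the methoxy group, so it is the only, and an activated, site for late entry of the carboxyl carbon.

## Retrosynthesis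

**22 ⇒ 21.** Only the O–Si bond of ring B is cut. The ring B phenol must be masked through ketene, Vilsmeier and chlorite chemistry, and a TIPS ether survives all of these. Fluoride acts at silicon, so the last step needs neither acid nor attack at the hindered carboxyl.

**21 ⇒ 20 ⇒ 18.** The C1–carboxyl bond is cut, first to the aldehyde 20 and then to the C1–H phenol 18. C1 is the single open position of ring A and is para to OH and ortho to OMe, so formylation has no regiochemical choice. Carrying the carboxyl through the ring synthesis was weighed and set aside (Alternative 3). The forward reactions must be a formylation mild enough for an ortho-prenyl phenol and an aldehyde oxidation that spares two trisubstituted alkenes.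

**18 ⇒ 9 + 13 (key).** Ring A is cut at C3–C4, C1–C2 and C4–C5, and the C1–C6 bond is traced to a 1,2-shift. This leads to the acyclic diazo enone 9 and the ynol ether 13. Against cutting the aryl–prenyl bonds, this cut fixes five substituents and the OMe/OH pattern by connectivity alone: the ynol ether oxygen becomes the methyl ether and the ketene oxygen the free hydroxyl. The precursors are achiral open chains with one defined alkene. The forward reaction must combine the ketene and the alkyne in a single orientation.

**13 ⇒ 10 + 11.** The C(sp)–C(sp3) bond is cut to lithium methoxyacetylide 12 (from chloroacetal 10) and prenyl bromide 11. A methyl ynol ether is needed because its alkyl group stays in the target.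

**9 ⇒ 7.** The C=N2 unit is removed from the methyl group of enone 7, via the trifluoroacetyl ketone 8. Diazo transfer through 8 is the established access to α,β-unsaturated α′-diazo ketones and needs only kinetic enolisation at the methyl group.

**7 ⇒ 4 + 6.** The C3=C4 alkene is cut by Horner–Wadsworth–Emmons olefination into keto phosphonate 4 and aldehyde 6, which is made in situ from alcohol 5. The keto phosphonate gives the methyl ketone directly, with no ester-to-ketone adjustment. The forward step must deliver the E alkene and must not move the β,γ-alkene of 6 into conjugation.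

**4 ⇒ 3 + 2, and 2 ⇒ 1.** The C–C bond between the phosphonate carbon and the phenethyl group is cut (alkylation of 3 by bromide 2). Bromide 2 is the silyl ether of commercial 1.

## Roads not taken

Alternative 1: Cut both aryl–prenyl bonds and start from a preformed bibenzyl resorcylate, methyl 4-hydroxy-2-methoxy-6-{2-[4-(TIPS-oxy)phenyl]ethyl}benzoate A1. The forward key step is double ortho-prenylation of the C4 phenol (phenoxide C-alkylation, or O-allylation and Claisen rearrangement twice) to the diprenyl ester A2. This is the route most chemists would draw first.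
- A1 itself needs a multi-step synthesis, including methylation of the chelated O2 while O4 is masked and later freed.
- The two prenylations occur at sites of different hindrance, with O- versus C-alkylation and chroman formation as competitors.
- A2 ends in a doubly ortho-substituted methyl benzoate that resists saponification.
- The chosen plan answers the same questions by connectivity, in fewer steps.

Alternative 2: Cut C1–C6 as in the biosynthesis. The precursor is a masked poly-β-carbonyl chain, dioxinone A3, carrying both prenyl groups. Thermolysis in methanol and aldol aromatisation would give methyl 2,4-dihydroxy-3,5-diprenyl-6-(arylethyl)benzoate A4.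
- The folding gives both oxygens free, and methylation then goes to the exposed O4, giving the wrong ether A5, unless further protection steps are added.
- A3 needs two C-prenylations at two different carbons of a polycarbonyl chain, which is not simpler than the ring it makes.

Alternative 3: Keep the ketene–alkyne annulation but carry the carboxyl through it as an ester on the ketene carbon, starting from diazo keto ester A6. This would give the protected acid A9 with all six substituents in one operation and save two steps.
- The cyclobutenone intermediate A7 carries an ester and the alkenyl group on the same ring carbon.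
- An acceptor prefers to rotate inward on ring opening. An ester turned toward the ketene can capture it through its carbonyl oxygen (oxa-6π closure) to give the 6-alkoxy-2-pyranone A8, a dead end.
- In the chosen route that carbon bears only hydrogen (15), so ring opening in the unproductive sense simply reverts.

Key step: step 6

## Route

Step 1
Reactants: 1 4-(2-bromoethyl)phenol
Product: 2 [4-(2-bromoethyl)phenoxy]tri(propan-2-yl)silane
Conditions: TIPSCl, imidazole, DMF, 0 °C → rt
Reagents that add atoms: chlorotri(propan-2-yl)silane, CC(C)[Si](Cl)(C(C)C)C(C)C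
Why: Phenol silylation; imidazole is too weak a base to form the phenoxide that would displace the bromide intramolecularly, and the aryl TIPS ether survives the bases, light, heat, Vilsmeier and chlorite conditions of steps 2 to 8 yet is cleaved by fluoride.

Step 2
Reactants: 3 diethyl (2-oxopropyl)phosphonate; 2 [4-(2-bromoethyl)phenoxy]tri(propan-2-yl)silane
Product: 4 diethyl (2-oxo-5-{4-[tri(propan-2-yl)silyloxy]phenyl}pentan-3-yl)phosphonate (racemic)
Conditions: 3, NaH (slight deficit), THF, 0 °C; then 2, NaI (cat.), DMSO, 60 °C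
Reagents that add atoms: none
Why: C-Alkylation (SN2, iodide catalysis) of the sodium salt of the β-keto phosphonate at the carbon between P and C=O; the soft stabilised carbanion favours substitution over elimination, and no free hydride remains to attack the silyl ether. The new stereocentre is racemic and is erased in step 3.

Step 3
Reactants: 5 4-methylpent-3-en-1-ol; 4 diethyl (2-oxo-5-{4-[tri(propan-2-yl)silyloxy]phenyl}pentan-3-yl)phosphonate
Product: 7 (3E)-7-methyl-3-(2-{4-[tri(propan-2-yl)silyloxy]phenyl}ethyl)octa-3,6-dien-2-one, via 4-methylpent-3-enal 6 (not isolated)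
Conditions: 5, Dess–Martin periodinane, NaHCO3, CH2Cl2, 0 °C (6 kept in cold solution); 4, NaH, THF, 0 °C; then 6, 0 °C → rt
Reagents that add atoms: none
Why: Buffered Dess–Martin oxidation gives the β,γ-unsaturated aldehyde 6 without conjugating its alkene, and the preformed phosphonate anion consumes it in a Horner–Wadsworth–Emmons olefination. The E alkene (acetyl trans to the C5 methylene) is the thermodynamically preferred outcome of the reversible addition; any Z isomer would be removed by chromatography.

Step 4
Reactants: 7 (3E)-7-methyl-3-(2-{4-[tri(propan-2-yl)silyloxy]phenyl}ethyl)octa-3,6-dien-2-one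
Product: 9 (3E)-1-diazo-7-methyl-3-(2-{4-[tri(propan-2-yl)silyloxy]phenyl}ethyl)octa-3,6-dien-2-one, via trifluoromethyl diketone 8 (not isolated)
Conditions: LiN(SiMe3)2, THF, −78 °C; CF3CO2CH2CF3; then MsN3, Et3N, H2O, MeCN, rt
Reagents that add atoms: methanesulfonyl azide, CS(=O)(=O)N=[N+]=[N-]
Why: Detrifluoroacetylative diazo transfer: kinetic deprotonation at the methyl group (cross-conjugated enolate, the doubly allylic C5–H is not removed at −78 °C), Claisen trifluoroacetylation to 8, then Regitz diazo transfer with loss of the trifluoroacetyl group. This is the standard access to α,β-unsaturated α′-diazo ketones and leaves the E alkene untouched.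

Step 5
Reactants: 10 2-chloro-1,1-dimethoxyethane; 11 1-bromo-3-methylbut-2-ene
Product: 13 1-methoxy-5-methylhex-4-en-1-yne, via lithium methoxyacetylide 12 (not isolated)
Conditions: LiNEt2 (from Et2NH and n-BuLi, 3 equiv), THF, 0 °C; then 11, DMPU, −78 °C → rt
Reagents that add atoms: none
Why: Two eliminations (MeOH, then HCl) and deprotonation give lithium methoxyacetylide 12, which is C-alkylated by the primary allylic bromide (SN2); three equivalents of amide leave no base to isomerise the skipped enyne. A methyl ynol ether has no hydrogen β to oxygen and so cannot fragment by retro-ene reaction at the temperature of step 6.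

Step 6
Reactants: 9 (3E)-1-diazo-7-methyl-3-(2-{4-[tri(propan-2-yl)silyloxy]phenyl}ethyl)octa-3,6-dien-2-one; 13 1-methoxy-5-methylhex-4-en-1-yne
Product: 18 3-methoxy-2,6-bis(3-methylbut-2-en-1-yl)-5-(2-{4-[tri(propan-2-yl)silyloxy]phenyl}ethyl)phenol, via vinylketene 14 (not isolated), via alkenylcyclobutenone 15 (not isolated), via dienylketene 16 (not isolated), via cyclohexadienone 17 (not isolated)
Conditions: 13 (3 equiv), hν (365 nm), degassed ClCH2CH2Cl, rt; then 80 °C
Reagents that add atoms: none
Why: Irradiation of 9 triggers a Wolff rearrangement (loss of N2 and 1,2-shift of the alkenyl group with retention of its E geometry, which forms the future C1–C6 bond) to vinylketene 14. Ketene 14 and ynol ether 13 combine in a [2+2] cycloaddition in which the electrophilic ketene carbon (future C4) bonds to the prenyl-bearing alkyne carbon, the nucleophilic carbon β to oxygen, and the ketene α-carbon (future C1) bonds to the methoxy-bearing carbon (future C2), giving cyclobutenone 15. On warming, 15 opens by reversible conrotatory 4π electrocyclic cleavage to dienylketene 16, whose rotamer with the alkenyl arm turned toward the ketene closes by disrotatory 6π electrocyclisation (C4–C5) to dienone 17, which tautomerises to phenol 18. This is the vinylketene–alkynyl ether (Danheiser) benzannulation in its photochemical Wolff variant, the reaction by which alkoxyalkynes bearing an allylic chain give resorcinol monoethers with that chain between the two oxygens. The four-membered ring closes by [2+2] cycloaddition and ring A by 6π electrocyclisation; the sp3 ring carbons of 15 and 17 are racemic and transient, so no stereocentre needs control. The selectivity required is the orientation of the [2+2], which the polarisation of 13 secures and which alone places OMe at C2 next to C1–H and the prenyl group at C3 next to the new hydroxyl. The E geometry of 9 holds the C5 methylene and its alkene away from the ketene, which shuts off 1,5-hydrogen shift and intramolecular ketene–alkene cycloaddition, and ring opening of 15 in the unproductive sense only returns to 15 because that carbon bears hydrogen and nothing that can capture the ketene. The hydroxyl formed is flanked by two prenyl groups and is therefore a poor trap for 14, and the excess of 13 keeps the ketene concentration low.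

Step 7
Reactants: 18 3-methoxy-2,6-bis(3-methylbut-2-en-1-yl)-5-(2-{4-[tri(propan-2-yl)silyloxy]phenyl}ethyl)phenol
Product: 20 4-hydroxy-2-methoxy-3,5-bis(3-methylbut-2-en-1-yl)-6-(2-{4-[tri(propan-2-yl)silyloxy]phenyl}ethyl)benzaldehyde, via aryl iminium chloride 19 (not isolated)
Conditions: POCl3, DMF, 0 °C → rt; then aq. NaOAc, rt
Reagents that add atoms: N,N-dimethylformamide, CN(C)C=O; water, O
Why: Vilsmeier–Haack formylation at the only unsubstituted carbon of ring A, which is para to the hydroxyl and ortho to the methoxy group, so there is no regiochemical choice; ring B, a hindered aryl silyl ether with its para position blocked, is far less reactive. The chloroiminium salt is preformed in excess DMF, which holds the HCl, and hydrolysis in acetate buffer avoids acid closure of the ortho-prenyl phenol to a chroman.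

Step 8
Reactants: 20 4-hydroxy-2-methoxy-3,5-bis(3-methylbut-2-en-1-yl)-6-(2-{4-[tri(propan-2-yl)silyloxy]phenyl}ethyl)benzaldehyde
Product: 21 4-hydroxy-2-methoxy-3,5-bis(3-methylbut-2-en-1-yl)-6-(2-{4-[tri(propan-2-yl)silyloxy]phenyl}ethyl)benzoic acid
Conditions: NaClO2, NaH2PO4, 2-methylbut-2-ene (large excess), t-BuOH/H2O, 0 °C → rt
Reagents that add atoms: sodium chlorite, [Na+].[O-]Cl=O
Why: Pinnick oxidation of the aldehyde at about pH 4; the hypochlorous acid formed is taken up by the excess alkene, which outnumbers the two prenyl groups. Ring A has no free position to chlorinate and ring B is still silylated, which is why the oxidation precedes desilylation.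

Step 9
Reactants: 21 4-hydroxy-2-methoxy-3,5-bis(3-methylbut-2-en-1-yl)-6-(2-{4-[tri(propan-2-yl)silyloxy]phenyl}ethyl)benzoic acid
Product: 22 4-hydroxy-6-[2-(4-hydroxyphenyl)ethyl]-2-methoxy-3,5-bis(3-methylbut-2-en-1-yl)benzoic acid
Conditions: Bu4NF, THF, 0 °C → rt; aq. NH4Cl
Reagents that add atoms: none
Why: Fluoride cleaves the aryl Si–O bond by attack at silicon; no acid is used, so the prenyl groups and the electron-rich acid (prone to protodecarboxylation) are not endangered, and the work-up is only mildly acidic.

## Compound list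

1 | 4-(2-bromoethyl)phenol | Oc1ccc(CCBr)cc1 | starting material
2 | [4-(2-bromoethyl)phenoxy]tri(propan-2-yl)silane | CC(C)[Si](Oc1ccc(CCBr)cc1)(C(C)C)C(C)C | intermediate
3 | diethyl (2-oxopropyl)phosphonate | CCOP(=O)(CC(C)=O)OCC | starting material
4 | diethyl (2-oxo-5-{4-[tri(propan-2-yl)silyloxy]phenyl}pentan-3-yl)phosphonate (racemic) | CCOP(=O)(OCC)C(CCc1ccc(O[Si](C(C)C)(C(C)C)C(C)C)cc1)C(C)=O | intermediate
5 | 4-methylpent-3-en-1-ol | CC(C)=CCCO | starting material
6 | 4-methylpent-3-enal | CC(C)=CCC=O | intermediate (not isolated)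
7 | (3E)-7-methyl-3-(2-{4-[tri(propan-2-yl)silyloxy]phenyl}ethyl)octa-3,6-dien-2-one | CC(=O)/C(CCc1ccc(O[Si](C(C)C)(C(C)C)C(C)C)cc1)=C/CC=C(C)C | intermediate
8 | (5E)-1,1,1-trifluoro-9-methyl-5-(2-{4-[tri(propan-2-yl)silyloxy]phenyl}ethyl)deca-5,8-diene-2,4-dione | FC(F)(F)C(=O)CC(=O)/C(CCc1ccc(O[Si](C(C)C)(C(C)C)C(C)C)cc1)=C/CC=C(C)C | intermediate (not isolated)
9 | (3E)-1-diazo-7-methyl-3-(2-{4-[tri(propan-2-yl)silyloxy]phenyl}ethyl)octa-3,6-dien-2-one | [N-]=[N+]=CC(=O)/C(CCc1ccc(O[Si](C(C)C)(C(C)C)C(C)C)cc1)=C/CC=C(C)C | intermediate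
10 | 2-chloro-1,1-dimethoxyethane | COC(CCl)OC | starting material
11 | 1-bromo-3-methylbut-2-ene | CC(C)=CCBr | starting material
12 | lithium methoxyacetylide | [Li]C#COC | intermediate (not isolated)
13 | 1-methoxy-5-methylhex-4-en-1-yne | COC#CCC=C(C)C | intermediate
14 | (3E)-7-methyl-3-(2-{4-[tri(propan-2-yl)silyloxy]phenyl}ethyl)octa-1,3,6-trien-1-one (vinylketene) | O=C=C/C(CCc1ccc(O[Si](C(C)C)(C(C)C)C(C)C)cc1)=C/CC=C(C)C | intermediate (not isolated)
15 | 3-methoxy-2-(3-methylbut-2-en-1-yl)-4-[(3E)-7-methyl-1-{4-[tri(propan-2-yl)silyloxy]phenyl}octa-3,6-dien-3-yl]cyclobut-2-en-1-one (racemic) | COC1=C(CC=C(C)C)C(=O)C1/C(CCc2ccc(O[Si](C(C)C)(C(C)C)C(C)C)cc2)=C/CC=C(C)C | intermediate (not isolated)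
16 | (3E,5E)-3-methoxy-9-methyl-2-(3-methylbut-2-en-1-yl)-5-(2-{4-[tri(propan-2-yl)silyloxy]phenyl}ethyl)deca-1,3,5,8-tetraen-1-one (dienylketene) | O=C=C(CC=C(C)C)/C(OC)=C\C(CCc1ccc(O[Si](C(C)C)(C(C)C)C(C)C)cc1)=C\CC=C(C)C | intermediate (not isolated)
17 | 3-methoxy-2,6-bis(3-methylbut-2-en-1-yl)-5-(2-{4-[tri(propan-2-yl)silyloxy]phenyl}ethyl)cyclohexa-2,4-dien-1-one (racemic) | O=C1C(CC=C(C)C)=C(OC)C=C(CCc2ccc(O[Si](C(C)C)(C(C)C)C(C)C)cc2)C1CC=C(C)C | intermediate (not isolated)
18 | 3-methoxy-2,6-bis(3-methylbut-2-en-1-yl)-5-(2-{4-[tri(propan-2-yl)silyloxy]phenyl}ethyl)phenol | COc1cc(CCc2ccc(O[Si](C(C)C)(C(C)C)C(C)C)cc2)c(CC=C(C)C)c(O)c1CC=C(C)C | intermediate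
19 | N-{[4-hydroxy-2-methoxy-3,5-bis(3-methylbut-2-en-1-yl)-6-(2-{4-[tri(propan-2-yl)silyloxy]phenyl}ethyl)phenyl]methylidene}-N-methylmethanaminium chloride | C[N+](C)=Cc1c(OC)c(CC=C(C)C)c(O)c(CC=C(C)C)c1CCc1ccc(O[Si](C(C)C)(C(C)C)C(C)C)cc1.[Cl-] | intermediate (not isolated)
20 | 4-hydroxy-2-methoxy-3,5-bis(3-methylbut-2-en-1-yl)-6-(2-{4-[tri(propan-2-yl)silyloxy]phenyl}ethyl)benzaldehyde | COc1c(CC=C(C)C)c(O)c(CC=C(C)C)c(CCc2ccc(O[Si](C(C)C)(C(C)C)C(C)C)cc2)c1C=O | intermediate
21 | 4-hydroxy-2-methoxy-3,5-bis(3-methylbut-2-en-1-yl)-6-(2-{4-[tri(propan-2-yl)silyloxy]phenyl}ethyl)benzoic acid | COc1c(CC=C(C)C)c(O)c(CC=C(C)C)c(CCc2ccc(O[Si](C(C)C)(C(C)C)C(C)C)cc2)c1C(=O)O | intermediate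
22 | 4-hydroxy-6-[2-(4-hydroxyphenyl)ethyl]-2-methoxy-3,5-bis(3-methylbut-2-en-1-yl)benzoic acid | COc1c(CC=C(C)C)c(O)c(CC=C(C)C)c(CCc2ccc(O)cc2)c1C(=O)O | target

## Step count and risk

Total step count: 9. Longest linear sequence: 8 steps (1, 2, 3, 4, 6, 7, 8, 9, starting from 1). Step 5 is a one-step side branch.

**Step 6 (key step).** What may go wrong:
- Light-induced E-to-Z isomerisation of the enone before or after the Wolff shift, after which the Z vinylketene is lost by 1,5-hydrogen shift or by intramolecular [2+2] addition to the prenyl alkene.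
- Carbene addition to the ynol ether before rearrangement.
- Acylation of the product phenol by the ketene.

Fallback: a thermal route through a cyclobutenone, which needs neither light nor a diazo compound. It sets out from bromide 2 and comes back at 18. Bromide 2 is alkylated with LiC≡CH·H2NCH2CH2NH2 in DMSO to give [4-(but-3-yn-1-yl)phenoxy]tri(propan-2-yl)silane F1. Dichloroketene (Cl3CCOCl, Zn(Cu), Et2O) adds to F1 to give 4,4-dichloro-3-(2-{4-[tri(propan-2-yl)silyloxy]phenyl}ethyl)cyclobut-2-en-1-one F2. Zn in AcOH/TMEDA reduces F2 to 3-(2-{4-[tri(propan-2-yl)silyloxy]phenyl}ethyl)cyclobut-2-en-1-one F3. Heating F3 with 13 in toluene at 80 °C gives, through a vinylketene with an unsubstituted terminus, 3-methoxy-2-(3-methylbut-2-en-1-yl)-5-(2-{4-[tri(propan-2-yl)silyloxy]phenyl}ethyl)phenol F4. C-Prenylation of the sodium phenoxide of F4 at its free ortho carbon (NaH, toluene, 11) then returns to 18.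

**Step 7.** What may go wrong: acid-promoted cyclisation of a prenyl group onto the neighbouring hydroxyl (chroman formation) under the influence of HCl and the chloroiminium salt, or stalling at O-formylation.

Fallback: introduce the carbon under basic conditions. It sets out from 18 and comes back at 20. The phenoxide of 18 is hydroxymethylated at its para carbon with aqueous formaldehyde and KOH to give 4-(hydroxymethyl)-3-methoxy-2,6-bis(3-methylbut-2-en-1-yl)-5-(2-{4-[tri(propan-2-yl)silyloxy]phenyl}ethyl)phenol F5. The benzylic alcohol of F5 is oxidised with MnO2 in CH2Cl2 to aldehyde 20.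

**Step 3.** What may go wrong: base-induced migration of the alkene of 6 into conjugation before olefination, slow reaction of the hindered α-branched keto phosphonate, and erosion of E selectivity.

Fallback: make the alkene by metathesis, without aldehyde 6. It sets out from 4 and comes back at 7. Olefination of 4 with aqueous formaldehyde and K2CO3 gives 3-methylidene-5-{4-[tri(propan-2-yl)silyloxy]phenyl}pentan-2-one F6. Cross-metathesis of F6 with commercial 5-methylhexa-1,4-diene (second-generation Hoveyda–Grubbs catalyst, CH2Cl2, 40 °C) gives 7, with the E alkene expected under thermodynamic control.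

**Step 5.** What may go wrong: attack of the acetylide at the tertiary terminus of the allylic bromide, base-induced isomerisation of the skipped enyne to an allene or conjugated enyne, and loss of the volatile product on isolation.

Fallback: use the parent ynol ether and add the C3 prenyl group afterwards. It sets out from 10 and 9 and comes back at 18. Chloroacetal 10 with NaNH2 in liquid NH3, followed by protonation and distillation, gives methoxyethyne F7. Benzannulation of 9 with F7 under the conditions of step 6 gives 5-methoxy-2-(3-methylbut-2-en-1-yl)-3-(2-{4-[tri(propan-2-yl)silyloxy]phenyl}ethyl)phenol F8. C-Prenylation of the sodium phenoxide of F8 at the free ortho carbon between OH and OMe (NaH, toluene, 11) gives 18.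

## Further compounds

F1 | step 6 | [4-(but-3-yn-1-yl)phenoxy]tri(propan-2-yl)silane | C#CCCc1ccc(O[Si](C(C)C)(C(C)C)C(C)C)cc1
F2 | step 6 | 4,4-dichloro-3-(2-{4-[tri(propan-2-yl)silyloxy]phenyl}ethyl)cyclobut-2-en-1-one | O=C1C=C(CCc2ccc(O[Si](C(C)C)(C(C)C)C(C)C)cc2)C1(Cl)Cl
F3 | step 6 | 3-(2-{4-[tri(propan-2-yl)silyloxy]phenyl}ethyl)cyclobut-2-en-1-one | O=C1C=C(CCc2ccc(O[Si](C(C)C)(C(C)C)C(C)C)cc2)C1
F4 | step 6 | 3-methoxy-2-(3-methylbut-2-en-1-yl)-5-(2-{4-[tri(propan-2-yl)silyloxy]phenyl}ethyl)phenol | COc1cc(CCc2ccc(O[Si](C(C)C)(C(C)C)C(C)C)cc2)cc(O)c1CC=C(C)C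
F5 | step 7 | 4-(hydroxymethyl)-3-methoxy-2,6-bis(3-methylbut-2-en-1-yl)-5-(2-{4-[tri(propan-2-yl)silyloxy]phenyl}ethyl)phenol | COc1c(CC=C(C)C)c(O)c(CC=C(C)C)c(CCc2ccc(O[Si](C(C)C)(C(C)C)C(C)C)cc2)c1CO
F6 | step 3 | 3-methylidene-5-{4-[tri(propan-2-yl)silyloxy]phenyl}pentan-2-one | CC(=O)C(=C)CCc1ccc(O[Si](C(C)C)(C(C)C)C(C)C)cc1
F7 | step 5 | methoxyethyne | COC#C
F8 | step 5 | 5-methoxy-2-(3-methylbut-2-en-1-yl)-3-(2-{4-[tri(propan-2-yl)silyloxy]phenyl}ethyl)phenol | COc1cc(O)c(CC=C(C)C)c(CCc2ccc(O[Si](C(C)C)(C(C)C)C(C)C)cc2)c1
A1 | alternative 1 | methyl 4-hydroxy-2-methoxy-6-(2-{4-[tri(propan-2-yl)silyloxy]phenyl}ethyl)benzoate | COC(=O)c1c(OC)cc(O)cc1CCc1ccc(O[Si](C(C)C)(C(C)C)C(C)C)cc1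
A2 | alternative 1 | methyl 4-hydroxy-2-methoxy-3,5-bis(3-methylbut-2-en-1-yl)-6-(2-{4-[tri(propan-2-yl)silyloxy]phenyl}ethyl)benzoate | COC(=O)c1c(OC)c(CC=C(C)C)c(O)c(CC=C(C)C)c1CCc1ccc(O[Si](C(C)C)(C(C)C)C(C)C)cc1
A3 | alternative 2 | 2,2-dimethyl-6-[1,3-bis(3-methylbut-2-en-1-yl)-2,4-dioxo-6-{4-[tri(propan-2-yl)silyloxy]phenyl}hexyl]-4H-1,3-dioxin-4-one | CC1(C)OC(=O)C=C(O1)C(CC=C(C)C)C(=O)C(CC=C(C)C)C(=O)CCc1ccc(O[Si](C(C)C)(C(C)C)C(C)C)cc1
A4 | alternative 2 | methyl 2,4-dihydroxy-3,5-bis(3-methylbut-2-en-1-yl)-6-(2-{4-[tri(propan-2-yl)silyloxy]phenyl}ethyl)benzoate | COC(=O)c1c(O)c(CC=C(C)C)c(O)c(CC=C(C)C)c1CCc1ccc(O[Si](C(C)C)(C(C)C)C(C)C)cc1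
A5 | alternative 2 | methyl 2-hydroxy-4-methoxy-3,5-bis(3-methylbut-2-en-1-yl)-6-(2-{4-[tri(propan-2-yl)silyloxy]phenyl}ethyl)benzoate | COC(=O)c1c(O)c(CC=C(C)C)c(OC)c(CC=C(C)C)c1CCc1ccc(O[Si](C(C)C)(C(C)C)C(C)C)cc1
A6 | alternative 3 | 2-(trimethylsilyl)ethyl (4E)-2-diazo-8-methyl-3-oxo-4-(2-{4-[tri(propan-2-yl)silyloxy]phenyl}ethyl)nona-4,7-dienoate | C[Si](C)(C)CCOC(=O)C(=[N+]=[N-])C(=O)/C(CCc1ccc(O[Si](C(C)C)(C(C)C)C(C)C)cc1)=C/CC=C(C)C
A7 | alternative 3 | 2-(trimethylsilyl)ethyl 2-methoxy-3-(3-methylbut-2-en-1-yl)-4-oxo-1-[(3E)-7-methyl-1-{4-[tri(propan-2-yl)silyloxy]phenyl}octa-3,6-dien-3-yl]cyclobut-2-ene-1-carboxylate (racemic) | COC1=C(CC=C(C)C)C(=O)C1(C(=O)OCC[Si](C)(C)C)/C(CCc2ccc(O[Si](C(C)C)(C(C)C)C(C)C)cc2)=C/CC=C(C)C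
A8 | alternative 3 | 4-methoxy-3-(3-methylbut-2-en-1-yl)-5-[(3E)-7-methyl-1-{4-[tri(propan-2-yl)silyloxy]phenyl}octa-3,6-dien-3-yl]-6-[2-(trimethylsilyl)ethoxy]-2H-pyran-2-one | O=C1OC(OCC[Si](C)(C)C)=C(C(OC)=C1CC=C(C)C)/C(CCc2ccc(O[Si](C(C)C)(C(C)C)C(C)C)cc2)=C/CC=C(C)C
A9 | alternative 3 | 2-(trimethylsilyl)ethyl 4-hydroxy-2-methoxy-3,5-bis(3-methylbut-2-en-1-yl)-6-(2-{4-[tri(propan-2-yl)silyloxy]phenyl}ethyl)benzoate | COc1c(CC=C(C)C)c(O)c(CC=C(C)C)c(CCc2ccc(O[Si](C(C)C)(C(C)C)C(C)C)cc2)c1C(=O)OCC[Si](C)(C)C
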